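**Retrosynthetic overview**
1. Target ⇐ its 5,5'-di-O-methyl ether (peri-demethylation) ⇐ a 6,8'-binaphthalene-4,4'-diol (para-oxidation installs the C1/C1' oxygens).
2. Both ethoxy-bearing (quinonoid) rings close last and together, by a two-fold intramolecular aldol condensation of a biaryl in which each ring carries an ArCOCH2OEt ketone and an ortho CH2CHO group (masked as an enol ether).
3. The C6–C8' axis ⇐ atroposelective Suzuki coupling of an aryl chloride (ring A) with an aryl boronate (ring B).
4. Each benzene fragment: the 2-ethoxyacetyl group by ortho-lithiation between two oxygens plus a Weinreb amide; the masked CH2CHO by Suzuki coupling of an aryl triflate with 2-ethoxyvinyl-Bpin.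
5. Ring order: the two methyl-bearing benzenoid rings are bought (3,5-dimethoxytoluene, 3-methoxy-5-methylphenol) → biaryl → both quinonoid rings (aldol) → oxidation.

Assumption: the SMILES has no stereodescriptor; the only stereogenic element is the tetra-ortho-substituted 6,8' axis. I take "single enantiomer" to mean one atropisomer, set in step 14 (the ligand enantiomer selects the hand), and write SMILES without an axial descriptor, as given.

**Route**

Step 1
Reactants: 1 ethoxyacetic acid; 2 N,O-dimethylhydroxylamine hydrochloride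
Product: 3 2-ethoxy-N-methoxy-N-methylacetamide
Conditions: CDI, CH2Cl2, 0 °C→rt; then 2, Et3N
Reagents that add atoms: none
Why: Amidation via the acyl imidazolide gives the Weinreb amide used to acylate both aryllithiums.

Step 2
Reactants: 4 3,5-dimethoxytoluene; 3
Product: 5 1-(2,6-dimethoxy-4-methylphenyl)-2-ethoxyethan-1-one
Conditions: n-BuLi, THF, 0 °C→rt; then 3, −78→0 °C; aq NH4Cl
Reagents that add atoms: none
Why: Directed ortho-metalation removes the C–H between the two OMe groups, and Weinreb acylation stops at the ketone.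

Step 3
Reactants: 5
Product: 6 2-ethoxy-1-(2-hydroxy-6-methoxy-4-methylphenyl)ethan-1-one
Conditions: BCl3 (1.1 equiv), CH2Cl2, −78→0 °C
Reagents that add atoms: none
Why: Chelation-assisted mono-demethylation ortho to the ketone; the substrate is symmetric so one product forms, and the boron chelate blocks a second cleavage.

Step 4
Reactants: 6
Product: 7 1-(3-chloro-2-hydroxy-6-methoxy-4-methylphenyl)-2-ethoxyethan-1-one
Conditions: NCS (1.05 equiv), DMF, 0 °C→rt
Reagents that add atoms: N-chlorosuccinimide, ClN1C(=O)CCC1=O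
Why: Electrophilic aromatic chlorination; the chelated OH is a weakened donor, so OMe directs para, to the carbon that is also ortho to OH.

Step 5
Reactants: 7
Product: 8 2-chloro-6-(2-ethoxyacetyl)-5-methoxy-3-methylphenyl trifluoromethanesulfonate
Conditions: Tf2O, pyridine, CH2Cl2, 0 °C
Reagents that add atoms: triflic anhydride, FC(F)(F)S(=O)(=O)OS(=O)(=O)C(F)(F)F
Why: O-sulfonylation turns the phenol into a cross-coupling handle.

Step 6
Reactants: 8; 9 (E)-2-(2-ethoxyvinyl)-4,4,5,5-tetramethyl-1,3,2-dioxaborolane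
Product: 10 (E)-1-[3-chloro-2-(2-ethoxyvinyl)-6-methoxy-4-methylphenyl]-2-ethoxyethan-1-one
Conditions: PdCl2(dppf) 5 mol %, K3PO4, dioxane/H2O, 80 °C
Reagents that add atoms: none
Why: Suzuki–Miyaura coupling at the C–OTf bond (ortho to acyl); the electron-rich, unactivated C–Cl bond is inert to Pd/dppf.

Step 7
Reactants: 10
Product: 11 (E)-2-ethoxy-1-[2-(2-ethoxyvinyl)-6-methoxy-4-methyl-3-(4,4,5,5-tetramethyl-1,3,2-dioxaborolan-2-yl)phenyl]ethan-1-one
Conditions: B2pin2, Pd2(dba)3/XPhos, KOAc, dioxane, 100 °C
Reagents that add atoms: bis(pinacolato)diboron, CC1(C)OB(OC1(C)C)B1OC(C)(C)C(C)(C)O1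
Why: Miyaura borylation of the hindered aryl chloride; KOAc leaves the ketone and enol ether untouched.

Step 8
Reactants: 12 3-methoxy-5-methylphenol
Product: 13 4-chloro-3-methoxy-5-methylphenol
Conditions: SO2Cl2 (1.0 equiv), CH2Cl2, 0 °C; minor isomers removed by crystallisation or chromatography
Reagents that add atoms: sulfuryl chloride, ClS(Cl)(=O)=O
Why: Electrophilic chlorination para to the free OH, the strongest donor, as for 3,5-dimethylphenol.

Step 9
Reactants: 13
Product: 14 2-chloro-1-methoxy-5-(methoxymethoxy)-3-methylbenzene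
Conditions: MOMCl, i-Pr2NEt, CH2Cl2, 0 °C→rt
Reagents that add atoms: chloromethyl methyl ether, COCCl
Why: MOM protection also provides a strong directing group for the next lithiation.

Step 10
Reactants: 14; 3
Product: 15 1-[3-chloro-2-methoxy-6-(methoxymethoxy)-4-methylphenyl]-2-ethoxyethan-1-one
Conditions: n-BuLi, THF, −78→0 °C; then 3, −78 °C
Reagents that add atoms: none
Why: Directed ortho-metalation at the C–H flanked by OMOM and OMe; the aryl chloride does not exchange with n-BuLi and has no ortho H.

Step 11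
Reactants: 15
Product: 16 1-(3-chloro-6-hydroxy-2-methoxy-4-methylphenyl)-2-ethoxyethan-1-one
Conditions: 3 M HCl, MeOH, 40 °C
Reagents that add atoms: none
Why: Acidic acetal cleavage removes the MOM group only.

Step 12
Reactants: 16
Product: 17 4-chloro-2-(2-ethoxyacetyl)-3-methoxy-5-methylphenyl trifluoromethanesulfonate
Conditions: Tf2O, pyridine, CH2Cl2, 0 °C
Reagents that add atoms: triflic anhydride, FC(F)(F)S(=O)(=O)OS(=O)(=O)C(F)(F)F
Why: Triflation of the phenol, as in step 5.

Step 13
Reactants: 17; 9
Product: 18 (E)-1-[3-chloro-6-(2-ethoxyvinyl)-2-methoxy-4-methylphenyl]-2-ethoxyethan-1-one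
Conditions: PdCl2(dppf) 5 mol %, K3PO4, dioxane/H2O, 80 °C
Reagents that add atoms: none
Why: Triflate-selective Suzuki–Miyaura coupling; the chloride is kept for the biaryl coupling.

Step 14
Reactants: 18; 11
Product: 19 1,1'-{2,4'-dimethoxy-6,6'-dimethyl-2',4-bis[(E)-2-ethoxyvinyl]biphenyl-3,3'-diyl}bis(2-ethoxyethan-1-one), single atropisomer
Conditions: Pd(OAc)2 5 mol %, (R)-BaryPhos (P-chiral monophosphine), K3PO4, toluene/H2O, 80–90 °C; enrich to >99% ee by recrystallisation or chiral SFC
Reagents that add atoms: none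
Why: Atroposelective Suzuki–Miyaura coupling forms the C6–C8' bond; the chiral ligand sets the axis (sense checked by CD, the other ligand enantiomer gives the antipode), and the tetra-ortho axis does not rotate at these temperatures.

Step 15
Reactants: 19
Product: 20 3,3'-diethoxy-5,5'-dimethoxy-7,7'-dimethyl-[6,8'-binaphthalene]-4,4'-diol
Conditions: 2 M HCl, THF, 40 °C; then K2CO3, MeOH, Ar, rt→50 °C (one pot)
Reagents that add atoms: none (water enters and leaves again)
Why: Two-fold intramolecular aldol condensation: on each ring the ArCOCH2OEt enolate attacks the unmasked ortho CH2CHO, then dehydration and tautomerisation give the naphthol. This closes both rings with OEt fixed next to the C4 oxygen; no new stereocentre forms and the axis is untouched.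

Step 16
Reactants: 20
Product: 21 3,3'-diethoxy-5,5'-dimethoxy-7,7'-dimethyl-[6,8'-binaphthalene]-1,1',4,4'-tetraone
Conditions: Fremy's salt (5 equiv), KH2PO4 buffer, acetone/H2O, rt
Reagents that add atoms: potassium nitrosodisulfonate, [K+].[K+].[O]N(S(=O)(=O)[O-])S(=O)(=O)[O-]
Why: Teuber oxidation of each 1-naphthol-type ring at its free para position (C1, C1') gives the 1,4-quinones; the ortho positions are blocked by OEt.

Step 17
Reactants: 21
Product: 22 3,3'-diethoxyisodiospyrin
Conditions: BCl3 (4–5 equiv), CH2Cl2, −78→−20 °C; quench with EtOH/aq NaHCO3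
Reagents that add atoms: none
Why: Chelation-controlled cleavage of the two peri-methoxy groups (six-membered C4=O···B···O5 chelate); the low temperature and EtOH quench protect the vinylogous ethyl esters.

**Compound list**
1 | ethoxyacetic acid | CCOCC(=O)O | starting material
2 | N,O-dimethylhydroxylamine hydrochloride | CNOC.Cl | starting material
3 | 2-ethoxy-N-methoxy-N-methylacetamide | CCOCC(=O)N(C)OC | intermediate
4 | 3,5-dimethoxytoluene | COc1cc(C)cc(OC)c1 | starting material
5 | 1-(2,6-dimethoxy-4-methylphenyl)-2-ethoxyethan-1-one | CCOCC(=O)c1c(OC)cc(C)cc1OC | intermediate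
6 | 2-ethoxy-1-(2-hydroxy-6-methoxy-4-methylphenyl)ethan-1-one | CCOCC(=O)c1c(O)cc(C)cc1OC | intermediate
7 | 1-(3-chloro-2-hydroxy-6-methoxy-4-methylphenyl)-2-ethoxyethan-1-one | CCOCC(=O)c1c(O)c(Cl)c(C)cc1OC | intermediate
8 | 2-chloro-6-(2-ethoxyacetyl)-5-methoxy-3-methylphenyl triflate | CCOCC(=O)c1c(OS(=O)(=O)C(F)(F)F)c(Cl)c(C)cc1OC | intermediate
9 | (E)-2-(2-ethoxyvinyl)-4,4,5,5-tetramethyl-1,3,2-dioxaborolane | CCO/C=C/B1OC(C)(C)C(C)(C)O1 | starting material
10 | (E)-1-[3-chloro-2-(2-ethoxyvinyl)-6-methoxy-4-methylphenyl]-2-ethoxyethan-1-one | CCOCC(=O)c1c(/C=C/OCC)c(Cl)c(C)cc1OC | intermediate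
11 | ring-B boronate (pinacol ester of 10 at the former C–Cl) | CCOCC(=O)c1c(/C=C/OCC)c(B2OC(C)(C)C(C)(C)O2)c(C)cc1OC | intermediate
12 | 3-methoxy-5-methylphenol | COc1cc(C)cc(O)c1 | starting material
13 | 4-chloro-3-methoxy-5-methylphenol | COc1cc(O)cc(C)c1Cl | intermediate
14 | 2-chloro-1-methoxy-5-(methoxymethoxy)-3-methylbenzene | COCOc1cc(C)c(Cl)c(OC)c1 | intermediate
15 | 1-[3-chloro-2-methoxy-6-(methoxymethoxy)-4-methylphenyl]-2-ethoxyethan-1-one | CCOCC(=O)c1c(OCOC)cc(C)c(Cl)c1OC | intermediate
16 | 1-(3-chloro-6-hydroxy-2-methoxy-4-methylphenyl)-2-ethoxyethan-1-one | CCOCC(=O)c1c(O)cc(C)c(Cl)c1OC | intermediate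
17 | 4-chloro-2-(2-ethoxyacetyl)-3-methoxy-5-methylphenyl triflate | CCOCC(=O)c1c(OS(=O)(=O)C(F)(F)F)cc(C)c(Cl)c1OC | intermediate
18 | (E)-1-[3-chloro-6-(2-ethoxyvinyl)-2-methoxy-4-methylphenyl]-2-ethoxyethan-1-one | CCOCC(=O)c1c(/C=C/OCC)cc(C)c(Cl)c1OC | intermediate
19 | biaryl bis(ethoxymethyl ketone) bis(enol ether), single atropisomer | CCOCC(=O)c1c(/C=C/OCC)cc(C)c(-c2c(C)cc(OC)c(C(=O)COCC)c2/C=C/OCC)c1OC | intermediate
20 | 3,3'-diethoxy-5,5'-dimethoxy-7,7'-dimethyl-[6,8'-binaphthalene]-4,4'-diol | CCOc1ccc2cc(C)c(-c3c(C)cc(OC)c4c(O)c(OCC)ccc34)c(OC)c2c1O | intermediate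
21 | 3,3'-diethoxy-5,5'-dimethoxy-7,7'-dimethyl-[6,8'-binaphthalene]-1,1',4,4'-tetraone | CCOC1=CC(=O)c2cc(C)c(-c3c(C)cc(OC)c4c3C(=O)C=C(OCC)C4=O)c(OC)c2C1=O | intermediate
22 | 3,3'-diethoxyisodiospyrin | CCOC1=CC(=O)c2cc(C)c(-c3c(C)cc(O)c4c3C(=O)C=C(OCC)C4=O)c(O)c2C1=O | target

**Totals**
Total steps: 17. Longest linear sequence: 11 (steps 1, 2–7, 14–17), i.e. 65% of the total.

**Three steps most likely to fail**
1. Step 14 (tetra-ortho atroposelective Suzuki with an aryl chloride). Fallback: couple racemically with an achiral bulky catalyst (Pd/SPhos or PEPPSI-IPent) and resolve bis-naphthol 20 as its diastereomeric bis-(1S)-camphanates (separate, then K2CO3/MeOH). Control of the axis then comes from resolution, not catalysis.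
2. Step 17 (peri-demethylation without touching the 3/3'-OEt vinylogous esters). Fallback: strip all four ethers (AlCl3 or BBr3) to the bis(3,5-dihydroxy)quinone, then re-etherify only the acidic 3/3'-OH with EtOH/HCl (Fischer-type etherification of 2-hydroxy-1,4-naphthoquinones; the peri phenols do not react).
3. Step 4 (site of chlorination; step 8 carries the same kind of risk). Fallback: place the chlorine before the acyl group. Chlorinate 3-methoxy-5-methylphenyl acetate (OMe alone directs para, to the carbon next to the O-acyl group), hydrolyse, protect as the MOM ether, then ortho-lithiate and acylate with 3 and remove MOM, as in steps 9–11, to reach 7.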